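**Plan**

1. Retrosynthetic cuts: first the C8–CH2 bond of the open prenyl group (back to a 5-O-prenyl ether), then the two ring D bonds C3'–C4'' and O4'–C2'' (C2'' = CMe2; back through the chromene to a 4'-O-1,1-dimethylpropargyl ether). What remains is (S)-naringenin 1.
2. Enabling feature: ring D is a C5 unit spanning O4' and C3' of ring B, and C3'/C5' are free, equivalent ortho CH positions. A C5 unit parked on O4' can therefore only move onto ring B and never meets the more nucleophilic ring A.
3. Forward order: rings A, C and B come intact from the flavanone. O7 is masked, O4' is propargylated, ring D closes thermally as a chromene and is saturated. Only then is the prenyl chain joined at O5, relayed to C8, and O7 unmasked.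
4. Stereochemistry: C2 (S), the only stereocentre, is bought with naringenin. No step creates a stereocentre, and conditions are chosen so that ring C does not open.

Key step: step 4

Assumption: (S)-naringenin of high enantiomeric purity is taken as a purchasable material (MOM = methoxymethyl). Because flavanones can racemise by reversible opening of ring C, the enantiomeric purity should be checked by chiral HPLC after steps 3 and 4.

**Route**

Step 1
Reactants: 1 (S)-naringenin; 2 chloromethyl methyl ether (MOMCl)
Product: 3 (2S)-5-hydroxy-2-(4-hydroxyphenyl)-7-(methoxymethoxy)chroman-4-one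
Conditions: MOMCl (1.05 equiv), i-Pr2NEt (1.2 equiv), THF, 0 °C
Reagents that add atoms: chloromethyl methyl ether (2), COCCl
Why: Williamson-type O-alkylation with an α-chloro ether should be selective because the 7-OH is a vinylogous acid para to the C4 carbonyl and is the only phenol appreciably ionised by the hindered amine, whereas the 5-OH is tied up in a hydrogen bond to C4=O and the 4'-OH is an ordinary phenol, and the weak base at 0 °C leaves C2 untouched.

Step 2
Reactants: 4 2-methylbut-3-yn-2-ol; 5 methyl chloroformate
Product: 7 methyl 2-methylbut-3-yn-2-yl carbonate, via lithium 2-methylbut-3-yn-2-olate 6 (not isolated)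
Conditions: n-BuLi (1.0 equiv), THF, −78 °C; then ClCO2Me, −78 °C to rt
Reagents that add atoms: methyl chloroformate (5), COC(=O)Cl
Why: Acylation of an alkoxide by a chloroformate: one equivalent of n-BuLi at −78 °C removes the hydroxyl proton in preference to the much less acidic alkyne C–H, and the resulting alkoxide 6 attacks methyl chloroformate at the carbonyl carbon.

Step 3
Reactants: 3 (S)-7-O-MOM-naringenin; 7 methyl 2-methylbut-3-yn-2-yl carbonate
Product: 8 (2S)-5-hydroxy-7-(methoxymethoxy)-2-[4-(2-methylbut-3-yn-2-yloxy)phenyl]chroman-4-one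
Conditions: 7 (1.3 equiv), CuCl2·2H2O (1 mol%), DBU (1.2 equiv), MeCN, −5 to 0 °C
Reagents that add atoms: methyl 2-methylbut-3-yn-2-yl carbonate (7), COC(=O)OC(C)(C)C#C
Why: Copper-catalysed propargylic substitution of a tertiary propargylic carbonate by a phenol: copper activation of the terminal alkyne lets the carbonate ionise at 0 °C, and the 4'-phenoxide, the only unchelated phenol left in 3, should add at the tertiary carbon, while the low temperature and the near-stoichiometric DBU are meant to keep base-induced opening of ring C slow.

Step 4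
Reactants: 8 (S)-7-O-MOM-4'-O-(1,1-dimethylpropargyl)naringenin
Product: 12 (2S)-2-(2,2-dimethyl-2H-chromen-6-yl)-5-hydroxy-7-(methoxymethoxy)chroman-4-one, via allenyl dienone 9 (not isolated), via ortho-allenylphenol 10 (not isolated), via ortho-quinone methide 11 (not isolated)
Conditions: degassed o-xylene, 140 °C, Ar
Reagents that add atoms: none
Why: Heating 8 triggers an aromatic propargyl Claisen [3,3] shift that breaks O4'–C2'' and joins the alkyne terminus to C3' to give allenyl dienone 9, which enolises to ortho-allenylphenol 10; a 1,5-hydrogen shift from the phenolic OH to the central allene carbon then gives the (Z)-ortho-quinone methide 11, and an oxa-6π electrocyclisation re-forms the O4'–C2'' bond and re-aromatises ring B. The closest known reaction type is the thermal rearrangement of aryl 1,1-dimethylpropargyl ethers to 2,2-dimethyl-2H-chromenes, which the gem-dimethyl group accelerates. Ring D, the only ring formed, closes by a thermally allowed disrotatory six-electron electrocyclisation of the 1-oxatriene in 11, the carbonyl oxygen bonding to the CMe2 terminus to give the six-membered pyran. No stereocentre is created, since the sp3 ring carbon of 9 disappears on enolisation and C2 is a spectator. The step needs site selectivity for ring B over ring A and between the two ortho carbons, which is secured because the C5 unit is delivered intramolecularly from O4' and because C3' and C5' are equivalent by rotation about the C2–C1' bond. It also needs retention at C2, which the base-free aprotic medium and the alkylated O4' (no phenoxide-driven opening of ring C) are expected to secure.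

Step 5
Reactants: 12 (S)-7-O-MOM chromene flavanone
Product: 13 (2S)-2-(2,2-dimethylchroman-6-yl)-5-hydroxy-7-(methoxymethoxy)chroman-4-one
Conditions: H2 (1 atm), 10% Pd/C, EtOAc, rt
Reagents that add atoms: none
Why: Heterogeneous catalytic hydrogenation should saturate the cis-disubstituted styrene-type double bond of ring D quickly at 1 atm in a neutral solvent, whereas the hydrogen-bonded aryl ketone, the benzylic C2–O1 bond and the MOM acetal react far more slowly, and the step is placed here because no prenyl double bond is present yet.

Step 6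
Reactants: 13 (S)-7-O-MOM chroman flavanone; 14 prenol (3-methylbut-2-en-1-ol)
Product: 15 (2S)-2-(2,2-dimethylchroman-6-yl)-7-(methoxymethoxy)-5-(3-methylbut-2-enyloxy)chroman-4-one
Conditions: prenol (1.5 equiv), PPh3, DIAD, THF, 0 °C to rt
Reagents that add atoms: prenol (14), CC(C)=CCO
Why: Mitsunobu etherification: the chelated 5-OH is too poor a nucleophile for clean base-mediated alkylation but acidic enough to serve as the pronucleophile, and it should be alkylated by SN2 displacement at the primary allylic carbon of activated prenol under neutral conditions that do not endanger C2.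

Step 7
Reactants: 15 5-O-prenyl ether
Product: 18 (2S)-2-(2,2-dimethylchroman-6-yl)-5-hydroxy-7-(methoxymethoxy)-8-(3-methylbut-2-enyl)chroman-4-one, via C6 dienone 16 (not isolated), via C8 dienone 17 (not isolated)
Conditions: Eu(fod)3 (10 mol%), CHCl3, 60 °C, sealed tube
Reagents that add atoms: none
Why: Aromatic Claisen rearrangement followed by a Cope rearrangement (para-Claisen sequence) under Lewis-acid catalysis: Eu(fod)3 bound between the C4 carbonyl and O5 should speed the [3,3] shift of the prenyl group to C6, the crowded 1,1-dimethylallyl dienone 16 should relieve strain by a second [3,3] shift to C8, and dienone 17 then enolises to the chelated 5-phenol with the prenyl group in its linear form.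

Step 8
Reactants: 18 7-O-MOM-8-prenyl flavanone
Product: 19 euchrenone a16, (2S)-2-(2,2-dimethylchroman-6-yl)-5,7-dihydroxy-8-(3-methylbut-2-enyl)chroman-4-one
Conditions: HCl (3 M in MeOH), rt to 40 °C
Reagents that add atoms: none
Why: Acid-catalysed acetal exchange (solvolysis of a phenolic MOM ether) transfers the methoxymethyl group to methanol under dilute HCl at mild temperature, conditions that ortho-prenyl phenols and the configuration at C2 of 5-hydroxyflavanones are expected to tolerate.

**Compound list**

1 | (S)-naringenin, (2S)-5,7-dihydroxy-2-(4-hydroxyphenyl)chroman-4-one | Oc1cc(O)c2c(c1)O[C@H](c1ccc(O)cc1)CC2=O | starting material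
2 | chloromethyl methyl ether | COCCl | starting material
3 | (2S)-5-hydroxy-2-(4-hydroxyphenyl)-7-(methoxymethoxy)chroman-4-one | COCOc1cc(O)c2c(c1)O[C@H](c1ccc(O)cc1)CC2=O | intermediate
4 | 2-methylbut-3-yn-2-ol | C#CC(C)(C)O | starting material
5 | methyl chloroformate | COC(=O)Cl | starting material
6 | lithium 2-methylbut-3-yn-2-olate | [Li+].[O-]C(C)(C)C#C | intermediate
7 | methyl 2-methylbut-3-yn-2-yl carbonate | COC(=O)OC(C)(C)C#C | intermediate
8 | (2S)-5-hydroxy-7-(methoxymethoxy)-2-[4-(2-methylbut-3-yn-2-yloxy)phenyl]chroman-4-one | COCOc1cc(O)c2c(c1)O[C@H](c1ccc(OC(C)(C)C#C)cc1)CC2=O | intermediate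
9 | (2S)-5-hydroxy-7-(methoxymethoxy)-2-[3-(3-methylbuta-1,2-dien-1-yl)-4-oxocyclohexa-1,5-dien-1-yl]chroman-4-one (allenyl dienone; sp3 ring carbon of either configuration) | COCOc1cc(O)c2c(c1)O[C@H](C1=CC(C=C=C(C)C)C(=O)C=C1)CC2=O | intermediate
10 | (2S)-5-hydroxy-2-[4-hydroxy-3-(3-methylbuta-1,2-dien-1-yl)phenyl]-7-(methoxymethoxy)chroman-4-one (ortho-allenylphenol) | COCOc1cc(O)c2c(c1)O[C@H](c1ccc(O)c(C=C=C(C)C)c1)CC2=O | intermediate
11 | (2S)-5-hydroxy-7-(methoxymethoxy)-2-[(3Z)-3-(3-methylbut-2-en-1-ylidene)-4-oxocyclohexa-1,5-dien-1-yl]chroman-4-one (ortho-quinone methide) | COCOc1cc(O)c2c(c1)O[C@H](C1=C/C(=C/C=C(C)C)C(=O)C=C1)CC2=O | intermediate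
12 | (2S)-2-(2,2-dimethyl-2H-chromen-6-yl)-5-hydroxy-7-(methoxymethoxy)chroman-4-one | COCOc1cc(O)c2c(c1)O[C@H](c1ccc3c(c1)C=CC(C)(C)O3)CC2=O | intermediate
13 | (2S)-2-(2,2-dimethylchroman-6-yl)-5-hydroxy-7-(methoxymethoxy)chroman-4-one | COCOc1cc(O)c2c(c1)O[C@H](c1ccc3c(c1)CCC(C)(C)O3)CC2=O | intermediate
14 | prenol, 3-methylbut-2-en-1-ol | CC(C)=CCO | starting material
15 | (2S)-2-(2,2-dimethylchroman-6-yl)-7-(methoxymethoxy)-5-(3-methylbut-2-enyloxy)chroman-4-one | COCOc1cc(OCC=C(C)C)c2c(c1)O[C@H](c1ccc3c(c1)CCC(C)(C)O3)CC2=O | intermediate
16 | (2S)-2-(2,2-dimethylchroman-6-yl)-7-(methoxymethoxy)-6-(2-methylbut-3-en-2-yl)-2,3-dihydro-4H-chromene-4,5(6H)-dione (C6 dienone; C6 of either configuration) | COCOC1=CC2=C(C(=O)C1C(C)(C)C=C)C(=O)C[C@@H](c1ccc3c(c1)CCC(C)(C)O3)O2 | intermediate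
17 | (2S)-2-(2,2-dimethylchroman-6-yl)-7-(methoxymethoxy)-8-(3-methylbut-2-enyl)-2,3-dihydro-4H-chromene-4,5(8H)-dione (C8 dienone; C8 of either configuration) | COCOC1=CC(=O)C2=C(C1CC=C(C)C)O[C@H](c1ccc3c(c1)CCC(C)(C)O3)CC2=O | intermediate
18 | (2S)-2-(2,2-dimethylchroman-6-yl)-5-hydroxy-7-(methoxymethoxy)-8-(3-methylbut-2-enyl)chroman-4-one | COCOc1cc(O)c2c(c1CC=C(C)C)O[C@H](c1ccc3c(c1)CCC(C)(C)O3)CC2=O | intermediate
19 | euchrenone a16, (2S)-2-(2,2-dimethylchroman-6-yl)-5,7-dihydroxy-8-(3-methylbut-2-enyl)chroman-4-one | CC(C)=CCc1c(O)cc(O)c2c1O[C@H](c1ccc3c(c1)CCC(C)(C)O3)CC2=O | target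

**Step count and risks**

Total step count: 8. Longest linear sequence: 7 steps from 1 (steps 1, 3, 4, 5, 6, 7, 8); step 2 is a one-step side branch.

Steps most likely to fail:

Step 3. What may go wrong: reversible base-induced opening of ring C, through the 4'-phenoxide or the C3 enolate, would erode the configuration at C2. Capture at the tertiary carbon may also be slow, with competing methoxycarbonyl transfer to the phenol. The fallback reverses the mode of activation: the electrophile is activated by acid and the phenol stays neutral. It sets out from 3 and 4. Alcohol 4 is added to trichloroacetonitrile (DBU cat., CH2Cl2, 0 °C) to give 2-methylbut-3-yn-2-yl 2,2,2-trichloroacetimidate F1. Phenol 3 is then alkylated with F1 under BF3·OEt2 (cat.) in CH2Cl2/cyclohexane at −30 °C, an acid-catalysed imidate etherification of the kind used for tert-alkyl aryl ethers. The route is rejoined at 8.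

Step 7. What may go wrong: the Cope relay may lose the race against enolisation of the C6 dienone, so that the C5 unit stays at C6 in its branched form. Lewis-acid ionisation of the allyl ether with loss of the prenyl group is the other risk. The fallback replaces the two concerted shifts by a dissociative O-to-C transfer from O7 and sets out from 13. The MOM group is removed there with HCl in MeOH, where no alkene is present, to give (2S)-2-(2,2-dimethylchroman-6-yl)-5,7-dihydroxychroman-4-one F2. A Mitsunobu reaction with one equivalent of prenol (PPh3, DIAD, THF, 0 °C) should alkylate only the acidic, unchelated 7-OH and give the 7-O-prenyl ether F3. Heating F3 over magnesium silicate MgSiO3 (Florisil) in toluene at about 100 °C should then move the prenyl group by a surface-promoted [1,3] shift to the ortho carbons. The C8 product is separated from any C6-prenylated material, and the route is rejoined directly at 19 with no final deprotection.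

Step 8. What may go wrong: acid-induced addition of the freed 7-OH across the neighbouring prenyl double bond (closure of an extra pyran ring), or hydration of that alkene, before the acetal is fully cleaved. The fallback changes the protecting group so that the last step is not acidic. It sets out from 13 and again removes the MOM group with HCl in MeOH to reach diol F2. Ac2O (1.1 equiv) in pyridine at 0 °C should acetylate only the 7-OH and give the 7-acetate F4. Mitsunobu prenylation of the chelated 5-OH (prenol, PPh3, DIAD) gives the 5-O-prenyl ether F5. The Claisen–Cope sequence with Eu(fod)3 (10 mol%) in CHCl3 at 60 °C gives the 8-prenyl 7-acetate F6. Brief transesterification with K2CO3 (cat.) in MeOH at 0 °C then rejoins the route at 19.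

**Further compounds**

F1 | step 3 | 2-methylbut-3-yn-2-yl 2,2,2-trichloroacetimidate | C#CC(C)(C)OC(=N)C(Cl)(Cl)Cl
F2 | step 7 | (2S)-2-(2,2-dimethylchroman-6-yl)-5,7-dihydroxychroman-4-one | Oc1cc(O)c2c(c1)O[C@H](c1ccc3c(c1)CCC(C)(C)O3)CC2=O
F3 | step 7 | (2S)-2-(2,2-dimethylchroman-6-yl)-5-hydroxy-7-(3-methylbut-2-enyloxy)chroman-4-one | CC(C)=CCOc1cc(O)c2c(c1)O[C@H](c1ccc3c(c1)CCC(C)(C)O3)CC2=O
F4 | step 8 | (2S)-7-acetoxy-2-(2,2-dimethylchroman-6-yl)-5-hydroxychroman-4-one | CC(=O)Oc1cc(O)c2c(c1)O[C@H](c1ccc3c(c1)CCC(C)(C)O3)CC2=O
F5 | step 8 | (2S)-7-acetoxy-2-(2,2-dimethylchroman-6-yl)-5-(3-methylbut-2-enyloxy)chroman-4-one | CC(=O)Oc1cc(OCC=C(C)C)c2c(c1)O[C@H](c1ccc3c(c1)CCC(C)(C)O3)CC2=O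
F6 | step 8 | (2S)-7-acetoxy-2-(2,2-dimethylchroman-6-yl)-5-hydroxy-8-(3-methylbut-2-enyl)chroman-4-one | CC(=O)Oc1cc(O)c2c(c1CC=C(C)C)O[C@H](c1ccc3c(c1)CCC(C)(C)O3)CC2=O
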